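**Strategy**

Everything rests on the ring-fusion bond C10–C1 (C2–C3 of the chroman), shared by the pyran ring and the ten-membered carbocycle. It is made first as the E-olefin C1=C10 of a ten-membered 1,5-dienol and only then turned into the fused single bond by a hetero-Diels–Alder reaction with an o-quinone methide. The key step exploits that C10 (methyl- and oxygen-bearing) and C1 (CH) are a former methyl ketone and aldehyde: one reductive carbonyl coupling closes the ten-membered ring from an acyclic keto aldehyde. That precursor comes from (R)-α-terpineol, whose ring carbons become C5–C10 and whose stereocentre becomes C7, by ozonolysis and Z-selective chain extension.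

Key step: step 6

Remark on numbering: germacrane locants are used for the ten-membered ring (C7 carries the 2-hydroxypropan-2-yl group, C4(Me)=C5 is the remaining olefin, C10 is the methyl- and O-bearing carbon, C1 the adjacent CH); C1' is the benzylic carbon that carries the isobutyl group.

Remark on the structure: the SMILES defines C4=C5 as Z (ring carbons C3 and C6 cis, methyl trans to C6); the route is planned for that geometry and for (7R, 10R, 1S, 1'S).

Assumption: 2,4-diformylphloroglucinol (11) is taken as a catalogue compound.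

**Route**

Step 1
Reactants: 1 (R)-(+)-α-terpineol
Product: 2 triethylsilyl ether of 1
Conditions: TESOTf, 2,6-lutidine, CH2Cl2, −78 → 0 °C
Reagents that add atoms: triethylsilyl trifluoromethanesulfonate, CC[Si](CC)(CC)OS(=O)(=O)C(F)(F)F
Why: Silylation of the tertiary alcohol with the reactive silyl triflate masks the hydroxyl, so that ozonolysis gives an open keto aldehyde instead of a lactol and the later titanium step meets no free OH; the stereocentre is untouched.

Step 2
Reactants: 2 triethylsilyl ether of 1
Product: 4 (3R)-6-oxo-3-[2-(triethylsilyloxy)propan-2-yl]heptanal, via secondary ozonide 3 (not isolated)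
Conditions: O3, CH2Cl2, −78 °C; then PPh3, −78 °C → rt
Reagents that add atoms: ozone, [O-][O+]=O
Why: Criegee ozonolysis with reductive work-up cleaves the only C=C bond of 2 into the C10 methyl ketone and the C5 aldehyde, and C7 is not affected.

Step 3
Reactants: 4 (3R)-6-oxo-3-[2-(triethylsilyloxy)propan-2-yl]heptanal
Product: 5 (5R,7Z)-8-iodo-5-[2-(triethylsilyloxy)propan-2-yl]non-7-en-2-one
Conditions: EtPPh3I, n-BuLi, THF, rt; I2, −78 °C; NaN(SiMe3)2, −78 → −20 °C; then 4, −78 °C
Reagents that add atoms: (1-iodoethylidene)triphenylphosphorane (made in the flask), CC(I)=P(c1ccccc1)(c1ccccc1)c1ccccc1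
Why: Stork–Zhao-type Wittig olefination with the α-iodo ylide should attack the aldehyde far faster than the methyl ketone at −78 °C and, under kinetic low-temperature control, place iodine cis to the C6 chain (Z).

Step 4
Reactants: 5 (5R,7Z)-8-iodo-5-[2-(triethylsilyloxy)propan-2-yl]non-7-en-2-one
Product: 6 (5R,7Z)-11,11-diethoxy-8-methyl-5-[2-(triethylsilyloxy)propan-2-yl]undec-7-en-2-one
Conditions: acrolein diethyl acetal, 9-BBN-H, THF, 0 °C → rt; then 5, PdCl2(dppf), AsPh3, Cs2CO3, DMF/H2O, rt
Reagents that add atoms: B-(3,3-diethoxypropyl)-9-borabicyclo[3.3.1]nonane (made in the flask from acrolein diethyl acetal and 9-BBN-H), CCOC(CCB1C2CCCC1CCC2)OCC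
Why: B-alkyl Suzuki–Miyaura coupling proceeds with retention of olefin geometry, so the three-carbon chain (C3–C1) replaces iodine cis to C6 and gives the Z-trisubstituted C4=C5 olefin, while ketone, acetal and silyl ether are inert.

Step 5
Reactants: 6 (5R,7Z)-11,11-diethoxy-8-methyl-5-[2-(triethylsilyloxy)propan-2-yl]undec-7-en-2-one
Product: 7 (4Z,7R)-4-methyl-10-oxo-7-[2-(triethylsilyloxy)propan-2-yl]undec-4-enal
Conditions: 10% aq. oxalic acid on SiO2, CH2Cl2, rt
Reagents that add atoms: water, O
Why: Mild acetal hydrolysis on wet acidic silica should free the C1 aldehyde without cleaving the tertiary silyl ether or isomerising the Z-olefin.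

Step 6
Reactants: 7 (4Z,7R)-4-methyl-10-oxo-7-[2-(triethylsilyloxy)propan-2-yl]undec-4-enal
Product: 9 triethyl({2-[(1R,3Z,7E)-4,8-dimethylcyclodeca-3,7-dien-1-yl]propan-2-yl}oxy)silane, via titanium pinacolate 8 (not isolated)
Conditions: TiCl3(DME)1.5, Zn–Cu couple, DME, reflux; 7 added by syringe pump over about 30 h (final concentration ≤ 0.005 M)
Reagents that add atoms: none
Why: Low-valent titanium (from TiCl3(DME)1.5 and Zn–Cu) transfers single electrons to both carbonyl groups of 7, the ketyl radicals at C1 and C10 couple on the metal to the titanium-bound pinacolate 8, and this is deoxygenated at reflux to the C1=C10 olefin with loss of titanium oxide. The closest known reaction type is the McMurry keto-aldehyde macrocyclisation, which has been used to close ten-membered germacrane-type rings with a trisubstituted olefin. The ten-membered carbocycle is closed by intramolecular carbonyl–carbonyl union of the two chain termini (a macrocyclisation in which both reacting carbons become ring members), run under slow addition and high dilution. No sp3 stereocentre is formed here; the new stereo-element is the E geometry of C1=C10, set in the stepwise deoxygenation of 8, where the carbon radical left after the first C–O cleavage can rotate so that the ring carbons C2 and C9 lie anti, and C10 and C1 become stereocentres only in step 8. The step needs ring closure over intermolecular coupling, which dilution secures, and E over Z geometry, which is the main risk; the Z-olefin C4=C5 turns the chain and brings C1 near C10, the tertiary hydroxyl is masked, and the E,Z-1,5-diene should not undergo Cope rearrangement in refluxing DME.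

Step 7
Reactants: 9 triethyl({2-[(1R,3Z,7E)-4,8-dimethylcyclodeca-3,7-dien-1-yl]propan-2-yl}oxy)silane
Product: 10 2-[(1R,3Z,7E)-4,8-dimethylcyclodeca-3,7-dien-1-yl]propan-2-ol
Conditions: Bu4NF, THF, rt
Reagents that add atoms: none
Why: Fluoride cleaves the Si–O bond under non-acidic conditions, which avoids acid-triggered transannular cyclisation of the 1,5-diene.

Step 8
Reactants: 10 2-[(1R,3Z,7E)-4,8-dimethylcyclodeca-3,7-dien-1-yl]propan-2-ol; 11 2,4-diformylphloroglucinol; 12 3-methylbutanal
Product: 14 target compound, via o-quinone methide 13 (not isolated)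
Conditions: ethylenediammonium diacetate (20 mol %), MeCN, 40 °C
Reagents that add atoms: none
Why: In a domino Knoevenagel/hetero-Diels–Alder reaction, amine-catalysed condensation of 11 and 12 gives the E-configured o-quinone methide 13, which should add as heterodiene to the strained E-olefin C1=C10 rather than to the Z-olefin C4=C5, with oxygen at the more substituted C10; suprafacial addition to the E-olefin fixes the trans ring fusion (C10, C1), the orientation with H-1 and C9 under the heterodiene fixes C1', and attack on the exposed outer face of the olefin in the conformer with the C7 substituent pseudo-equatorial should fix the sense relative to C7.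

**Compound list**

1 | (R)-(+)-α-terpineol, 2-[(1R)-4-methylcyclohex-3-en-1-yl]propan-2-ol | CC1=CC[C@@H](CC1)C(C)(C)O | starting material
2 | triethyl({2-[(1R)-4-methylcyclohex-3-en-1-yl]propan-2-yl}oxy)silane | CC1=CC[C@@H](CC1)C(C)(C)O[Si](CC)(CC)CC | intermediate
3 | secondary ozonide of 2 (1,2,4-trioxolane across the former olefinic carbons; both configurations at the two trioxolane carbons) | CC12CC[C@@H](C(C)(C)O[Si](CC)(CC)CC)CC(OO1)O2 | intermediate
4 | (3R)-6-oxo-3-[2-(triethylsilyloxy)propan-2-yl]heptanal | O=CC[C@H](C(C)(C)O[Si](CC)(CC)CC)CCC(C)=O | intermediate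
5 | (5R,7Z)-8-iodo-5-[2-(triethylsilyloxy)propan-2-yl]non-7-en-2-one | C/C(I)=C/C[C@H](C(C)(C)O[Si](CC)(CC)CC)CCC(C)=O | intermediate
6 | (5R,7Z)-11,11-diethoxy-8-methyl-5-[2-(triethylsilyloxy)propan-2-yl]undec-7-en-2-one | C/C(CCC(OCC)OCC)=C/C[C@H](C(C)(C)O[Si](CC)(CC)CC)CCC(C)=O | intermediate
7 | (4Z,7R)-4-methyl-10-oxo-7-[2-(triethylsilyloxy)propan-2-yl]undec-4-enal | C/C(CCC=O)=C/C[C@H](C(C)(C)O[Si](CC)(CC)CC)CCC(C)=O | intermediate
8 | titanium pinacolate of (5Z,8R)-1,5-dimethyl-8-[2-(triethylsilyloxy)propan-2-yl]cyclodec-5-ene-1,2-diol (drawn as the free diol; both configurations at C1 and C2) | C/C1=C/C[C@H](C(C)(C)O[Si](CC)(CC)CC)CCC(C)(O)C(O)CC1 | intermediate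
9 | triethyl({2-[(1R,3Z,7E)-4,8-dimethylcyclodeca-3,7-dien-1-yl]propan-2-yl}oxy)silane | C/C1=C/C[C@H](C(C)(C)O[Si](CC)(CC)CC)CC/C(C)=C/CC1 | intermediate
10 | 2-[(1R,3Z,7E)-4,8-dimethylcyclodeca-3,7-dien-1-yl]propan-2-ol, (7R)-(1E,4Z)-germacra-1(10),4-dien-11-ol | C/C1=C/C[C@H](C(C)(C)O)CC/C(C)=C/CC1 | intermediate
11 | 2,4-diformylphloroglucinol, 2,4,6-trihydroxybenzene-1,3-dicarbaldehyde | O=Cc1c(O)c(C=O)c(O)cc1O | starting material
12 | 3-methylbutanal (isovaleraldehyde) | CC(C)CC=O | starting material
13 | 2,4-dihydroxy-5-[(E)-3-methylbutylidene]-6-oxocyclohexa-1,3-diene-1,3-dicarbaldehyde (o-quinone methide) | CC(C)C/C=C1/C(=O)C(C=O)=C(O)C(C=O)=C1O | intermediate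
14 | target: 5,7-dihydroxy-4-isobutyl-2-methylchroman-6,8-dicarbaldehyde whose C2 and C3 are C10 and C1 of a (4Z,7R)-4-methyl-7-(2-hydroxypropan-2-yl)cyclodec-4-ene ring; C10 R, C1 S, C1' S, trans ring fusion | C/C1=C/C[C@H](C(C)(C)O)CC[C@@]2(C)Oc3c(C=O)c(O)c(C=O)c(O)c3[C@@H](CC(C)C)[C@@H]2CC1 | target

**Count and risks**

Total step count: 8. Longest linear sequence: 8 steps (from 1).

Steps most likely to fail:

1. Step 6 (key step). The deoxygenation may deliver the Z geometry at C1=C10, stop at the diol stage, or lose material to intermolecular coupling. Fallback: setting out from 7, a SmI2-mediated pinacol cyclisation (THF, high dilution) should give the trans-1,2-diol (1R,2R,5Z,8R)-1,5-dimethyl-8-[2-(triethylsilyloxy)propan-2-yl]cyclodec-5-ene-1,2-diol F1, isolated by chromatography. Thiocarbonyldiimidazole (toluene, heat) converts it into the cyclic thionocarbonate F2. Corey–Winter elimination with 1,3-dimethyl-2-phenyl-1,3,2-diazaphospholidine at 40 °C is a stereospecific syn-elimination, which turns the trans-diol into the E-olefin and comes back to the route at 9.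

2. Step 8. The cycloaddition may show poor facial or endo/exo selectivity, the diene may cyclise transannularly under the slightly acidic conditions, and the o-quinone methide may tautomerise to the styrene before it is trapped. Fallback: setting out from 9, with the bulkier silyloxy group kept on C11 to reinforce the conformational bias. Compounds 11, 12 and morpholine are first condensed to the Mannich base 2,4,6-trihydroxy-5-[3-methyl-1-(morpholin-4-yl)butyl]benzene-1,3-dicarbaldehyde F3. Heating F3 with 9 in toluene at 80 °C releases 13 under neutral conditions and should give the triethylsilyl ether of the target F4, whose diastereomers are easier to separate. Bu4NF in THF then comes back to the route at 14.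

3. Step 3. The iodo-olefination may lose Z-selectivity and conversion through de-iodination of the ylide, epoxide formation or attack at the ketone. Fallback: setting out from 4, dibromo-olefination (CBr4, PPh3, CH2Cl2, 0 °C) gives (5R)-8,8-dibromo-5-[2-(triethylsilyloxy)propan-2-yl]oct-7-en-2-one F5. A trans-selective Negishi monomethylation (Me2Zn, PdCl2(DPEphos), THF) replaces the bromine trans to the chain and gives (5R,7Z)-8-bromo-5-[2-(triethylsilyloxy)propan-2-yl]non-7-en-2-one F6. B-alkyl Suzuki coupling of F6 with the borane of step 4 (Pd(P(t-Bu)3)2, Cs2CO3, retention) comes back to the route at 6.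

**Further compounds**

F1 | step 6 | (1R,2R,5Z,8R)-1,5-dimethyl-8-[2-(triethylsilyloxy)propan-2-yl]cyclodec-5-ene-1,2-diol (trans-diol) | C/C1=C/C[C@H](C(C)(C)O[Si](CC)(CC)CC)CC[C@@](C)(O)[C@H](O)CC1
F2 | step 6 | cyclic thionocarbonate (1,3-dioxolane-2-thione) of F1 | C/C1=C/C[C@H](C(C)(C)O[Si](CC)(CC)CC)CC[C@@]2(C)OC(=S)O[C@@H]2CC1
F3 | step 8 | 2,4,6-trihydroxy-5-[3-methyl-1-(morpholin-4-yl)butyl]benzene-1,3-dicarbaldehyde (racemic) | CC(C)CC(N1CCOCC1)c1c(O)c(C=O)c(O)c(C=O)c1O
F4 | step 8 | triethylsilyl ether of 14 | C/C1=C/C[C@H](C(C)(C)O[Si](CC)(CC)CC)CC[C@@]2(C)Oc3c(C=O)c(O)c(C=O)c(O)c3[C@@H](CC(C)C)[C@@H]2CC1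
F5 | step 3 | (5R)-8,8-dibromo-5-[2-(triethylsilyloxy)propan-2-yl]oct-7-en-2-one | BrC(Br)=CC[C@H](C(C)(C)O[Si](CC)(CC)CC)CCC(C)=O
F6 | step 3 | (5R,7Z)-8-bromo-5-[2-(triethylsilyloxy)propan-2-yl]non-7-en-2-one | C/C(Br)=C/C[C@H](C(C)(C)O[Si](CC)(CC)CC)CCC(C)=O
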